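## Retrosynthetic overview

1. Endgame on a finished all-cis ring: side-chain oxirane (Shi epoxidation), both angelates (esterification of C5–OH and C8–OH), and the C7(=CH2)–C8–C11 chain built from a C1–CH2CH2O handle (oxidation, α-methylenation, allylation, cross-metathesis).
2. Ring oxirane from hydroxyl-directed epoxidation of the C3=C4 bond of a 2-methylcyclohex-2-en-1-ol; C5–OH from Luche reduction of a 6-acetoxy-2-methylcyclohex-2-enone; C6–H from decarboxylative protonation of an allyl β-keto ester.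
3. Enabling feature: in the six-membered ring, C4(CH3)–C5(O)–C6(OAc) is the α-carbon/carbonyl/α'-carbon triad of a 2-acetoxy-3-oxopentanoate, and C1–C2–C3 is the β-carbon/α-carbon/carbonyl carbon of an enal. The C3–C4 oxirane next to C5–O is therefore the retron of a cyclohex-2-enone made by a [3+3] Michael/aldol condensation.
4. Key disconnection: C1–C6 (conjugate addition) and C3–C4 (aldol condensation) in one flask from enal 2 and keto ester 5 under chiral secondary-amine catalysis; this also sets C1, which controls all later ring centres.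
5. Order of ring formation: cyclohexenone ring (step 4), ring oxirane (step 7), side-chain oxirane (step 15).

Key step: step 4

Remark on locants: ring C1 bears the side chain, C2 is CH2, C3/C4 are the oxirane carbons (C4 carries CH3), C5 carries the angelate, C6 the acetate; side chain C7 is the =CH2-bearing carbon, C8 carries the angelate, C9 is CH2, C10/C11 are the oxirane carbons. TBS = tert-butyldimethylsilyl.

Remark on reagents: compounds 1 and 3, the pentane solution of (−)-Ipc2B(allyl) and the L-fructose-derived Shi ketone (enantiomer of the usual D-fructose-derived catalyst, otherwise made from L-sorbose) are assumed to be purchasable.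

## Route

Step 1
Reactants: 1 3-[(TBS)oxy]propanal
Product: 2 (2E)-5-[(TBS)oxy]pent-2-enal
Conditions: Ph3P=CHCHO, toluene, 80 °C
Reagents that add atoms: (triphenylphosphoranylidene)acetaldehyde, O=CC=P(c1ccccc1)(c1ccccc1)c1ccccc1
Why: The stabilised formyl ylide should olefinate the aliphatic aldehyde once and give the E enal (Wittig reaction), with no stereocentre formed.

Step 2
Reactants: 3 methyl 3-oxopentanoate
Product: 4 prop-2-en-1-yl 3-oxopentanoate
Conditions: allyl alcohol (excess), DMAP (cat.), toluene, reflux, 4 Å molecular sieves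
Reagents that add atoms: allyl alcohol, C=CCO
Why: β-Keto esters exchange their alkoxy group readily on heating with an alcohol while methanol is removed (transesterification).

Step 3
Reactants: 4 prop-2-en-1-yl 3-oxopentanoate
Product: 5 prop-2-en-1-yl 2-acetoxy-3-oxopentanoate (racemic)
Conditions: Pb(OAc)4, benzene, rt
Reagents that add atoms: lead tetraacetate, CC(=O)O[Pb](OC(C)=O)(OC(C)=O)OC(C)=O
Why: Pb(OAc)4 should acetoxylate the enol of the β-keto ester at the carbon between the two carbonyl groups (α-acetoxylation of a 1,3-dicarbonyl compound); the new centre is racemic and is reset in step 5.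

Step 4
Reactants: 2 (2E)-5-[(TBS)oxy]pent-2-enal; 5 prop-2-en-1-yl 2-acetoxy-3-oxopentanoate
Product: 8 prop-2-en-1-yl (6S)-1-acetoxy-6-{2-[(TBS)oxy]ethyl}-3-methyl-2-oxocyclohex-3-ene-1-carboxylate (both epimers at the acetoxy carbon), via Michael adduct keto aldehyde 6 (not isolated), via aldol cyclohexanone 7 (not isolated)
Conditions: (S)-2-{bis[3,5-bis(trifluoromethyl)phenyl](trimethylsilyloxy)methyl}pyrrolidine (10 mol %), PhCO2H (10 mol %), toluene, rt; then Bn2NH·CF3CO2H (0.5 equiv), 50 °C, same flask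
Reagents that add atoms: none
Why: The amine condenses with enal 2 to an E,s-trans iminium ion whose β-carbon is attacked by the enol of keto ester 5 from the face opposite the bulky diaryl(silyloxy)methyl group (organocatalytic Michael addition), which forms the C1–C6 bond and gives 6. The ethyl ketone of 6 then closes onto the aldehyde (amine-salt-promoted intramolecular aldol, 6-(enolendo)-exo-trig) to 7 and loses water, which forms the C3–C4 bond as the conjugated C3=C4 bond of 8 (aldol condensation). The closest known reaction type is the one-flask amine-catalysed Michael/aldol-condensation [3+3] annulation of β-keto esters with enals to 5-substituted cyclohex-2-enones. The only lasting stereocentre is C1, set by the (S)-catalyst (attack on the Re face of the β-carbon of 2); the quaternary acetoxy carbon forms as a mixture that step 5 erases. The step needs 1,4- over 1,2-addition, secured by iminium activation and the soft doubly stabilised nucleophile. It also needs Michael addition through the acetoxy carbon and aldol closure through the ethyl CH2, secured because the acetoxy carbon is the only acidic 1,3-dicarbonyl position and becomes quaternary after the first bond, so the ketone can enolise only towards C4.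

Step 5
Reactants: 8 prop-2-en-1-yl (6S)-1-acetoxy-6-{2-[(TBS)oxy]ethyl}-3-methyl-2-oxocyclohex-3-ene-1-carboxylate
Product: 9 (1R,6S)-6-{2-[(TBS)oxy]ethyl}-3-methyl-2-oxocyclohex-3-en-1-yl acetate (acetate cis to the side chain)
Conditions: Pd(OAc)2 (5 mol %), PPh3 (15 mol %), HCO2H, Et3N, THF, 0 °C to rt
Reagents that add atoms: none
Why: Zerovalent palladium should ionise the allyl ester, formate reduces the allyl unit, and the β-keto carboxylate loses CO2 to an enol that is protonated at C6 anti to the C1 side chain, which strain against the in-plane acetoxy group holds pseudo-axial, so acetate and side chain should end up cis under kinetic control (Tsuji decarboxylative protonation).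

Step 6
Reactants: 9 (1R,6S)-6-{2-[(TBS)oxy]ethyl}-3-methyl-2-oxocyclohex-3-en-1-yl acetate
Product: 10 (1R,2S,6S)-6-{2-[(TBS)oxy]ethyl}-2-hydroxy-3-methylcyclohex-3-en-1-yl acetate (all-cis)
Conditions: NaBH4, CeCl3·7H2O, MeOH, −78 °C; AcOH quench
Reagents that add atoms: none
Why: 1,2-Reduction of the enone (Luche reduction) should deliver hydride anti to the axial C6–OAc bond (Felkin–Anh, axial attack), giving C5–OH cis to the acetate and to the side chain.

Step 7
Reactants: 10 (1R,2S,6S)-6-{2-[(TBS)oxy]ethyl}-2-hydroxy-3-methylcyclohex-3-en-1-yl acetate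
Product: 11 (1R,2R,3R,4R,6S)-4-{2-[(TBS)oxy]ethyl}-2-hydroxy-1-methyl-7-oxabicyclo[4.1.0]heptan-3-yl acetate
Conditions: VO(acac)2 (5 mol %), t-BuOOH (decane), CH2Cl2, 0 °C to rt
Reagents that add atoms: tert-butyl hydroperoxide, CC(C)(C)OO
Why: The vanadium-bound peroxide is delivered to the C3=C4 bond from the face of the allylic C5 hydroxyl (hydroxyl-directed VO(acac)2/t-BuOOH epoxidation), which sets both oxirane carbons cis to C5–OH.

Step 8
Reactants: 11 (1R,2R,3R,4R,6S)-4-{2-[(TBS)oxy]ethyl}-2-hydroxy-1-methyl-7-oxabicyclo[4.1.0]heptan-3-yl acetate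
Product: 12 (1S,2R,3R,4R,6S)-3-acetoxy-4-{2-[(TBS)oxy]ethyl}-1-methyl-7-oxabicyclo[4.1.0]heptan-2-yl (2Z)-2-methylbut-2-enoate
Conditions: angelic acid, 2,4,6-trichlorobenzoyl chloride, Et3N, toluene, rt; then 11, 75 °C
Reagents that add atoms: angelic acid, C/C=C(/C)C(=O)O
Why: The preformed mixed anhydride should acylate the hindered secondary alcohol at the angeloyl carbonyl without nucleophilic catalyst, which keeps the Z geometry (Yamaguchi esterification); no stereocentre changes.

Step 9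
Reactants: 12 (1S,2R,3R,4R,6S)-3-acetoxy-4-{2-[(TBS)oxy]ethyl}-1-methyl-7-oxabicyclo[4.1.0]heptan-2-yl (2Z)-2-methylbut-2-enoate
Product: 13 (1S,2R,3R,4R,6S)-3-acetoxy-4-(2-hydroxyethyl)-1-methyl-7-oxabicyclo[4.1.0]heptan-2-yl (2Z)-2-methylbut-2-enoate
Conditions: HF·pyridine, pyridine, THF, 0 °C
Reagents that add atoms: none
Why: Buffered fluoride should cleave the primary silyl ether while the esters and the oxirane are left intact (desilylation).

Step 10
Reactants: 13 (1S,2R,3R,4R,6S)-3-acetoxy-4-(2-hydroxyethyl)-1-methyl-7-oxabicyclo[4.1.0]heptan-2-yl (2Z)-2-methylbut-2-enoate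
Product: 14 (1S,2R,3R,4S,6S)-3-acetoxy-1-methyl-4-(2-oxoethyl)-7-oxabicyclo[4.1.0]heptan-2-yl (2Z)-2-methylbut-2-enoate
Conditions: Dess–Martin periodinane, NaHCO3, CH2Cl2, rt
Reagents that add atoms: none
Why: The buffered hypervalent-iodine oxidant should convert the primary alcohol into the aldehyde without touching the oxirane or the esters (Dess–Martin oxidation).

Step 11
Reactants: 14 (1S,2R,3R,4S,6S)-3-acetoxy-1-methyl-4-(2-oxoethyl)-7-oxabicyclo[4.1.0]heptan-2-yl (2Z)-2-methylbut-2-enoate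
Product: 16 (1S,2R,3R,4S,6S)-3-acetoxy-1-methyl-4-(3-oxoprop-1-en-2-yl)-7-oxabicyclo[4.1.0]heptan-2-yl (2Z)-2-methylbut-2-enoate, via Mannich base 15 (not isolated)
Conditions: CH2=NMe2+ I− (Eschenmoser's salt), Et3N, CH2Cl2, rt
Reagents that add atoms: N,N-dimethylmethyleneiminium iodide, C=[N+](C)C.[I-]
Why: Aminomethylation of the aldehyde at C7 followed by loss of dimethylamine should install the C7=CH2 group (Mannich reaction/β-elimination, α-methylenation); the transient C7 centre disappears.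

Step 12
Reactants: 16 (1S,2R,3R,4S,6S)-3-acetoxy-1-methyl-4-(3-oxoprop-1-en-2-yl)-7-oxabicyclo[4.1.0]heptan-2-yl (2Z)-2-methylbut-2-enoate
Product: 18 (1S,2R,3R,4S,6S)-3-acetoxy-4-[(3S)-3-hydroxyhexa-1,5-dien-2-yl]-1-methyl-7-oxabicyclo[4.1.0]heptan-2-yl (2Z)-2-methylbut-2-enoate, via borinate ester 17 (not isolated)
Conditions: (−)-Ipc2B(allyl) (pentane solution), Et2O, −78 °C; then aq NaOAc, H2O2, 0 °C to rt
Reagents that add atoms: (−)-B-allyldiisopinocampheylborane, C=CCB([C@@H]1C[C@@H]2C[C@@H](C2(C)C)[C@H]1C)[C@@H]1C[C@@H]2C[C@@H](C2(C)C)[C@H]1C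
Why: The allylborane should add 1,2 to the enal through a chair transition state on the Si face of the aldehyde under reagent control, setting C8 as S (Brown asymmetric allylation).

Step 13
Reactants: 18 (1S,2R,3R,4S,6S)-3-acetoxy-4-[(3S)-3-hydroxyhexa-1,5-dien-2-yl]-1-methyl-7-oxabicyclo[4.1.0]heptan-2-yl (2Z)-2-methylbut-2-enoate
Product: 19 (1S,2R,3R,4S,6S)-3-acetoxy-4-[(3S)-3-hydroxy-6-methylhepta-1,5-dien-2-yl]-1-methyl-7-oxabicyclo[4.1.0]heptan-2-yl (2Z)-2-methylbut-2-enoate
Conditions: 2-methyl-2-butene (excess), second-generation Grubbs catalyst (5 mol %), CH2Cl2, 40 °C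
Reagents that add atoms: 2-methyl-2-butene, CC=C(C)C
Why: Only the monosubstituted terminal alkene should enter the catalytic cycle, and exchange with excess 2-methyl-2-butene turns it into the prenyl group (olefin cross-metathesis); the 1,1-disubstituted and acrylate-type alkenes are unreactive.

Step 14
Reactants: 19 (1S,2R,3R,4S,6S)-3-acetoxy-4-[(3S)-3-hydroxy-6-methylhepta-1,5-dien-2-yl]-1-methyl-7-oxabicyclo[4.1.0]heptan-2-yl (2Z)-2-methylbut-2-enoate
Product: 20 (1S,2R,3R,4S,6S)-3-acetoxy-1-methyl-4-[(3S)-6-methyl-3-{[(2Z)-2-methylbut-2-enoyl]oxy}hepta-1,5-dien-2-yl]-7-oxabicyclo[4.1.0]heptan-2-yl (2Z)-2-methylbut-2-enoate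
Conditions: angelic acid, 2,4,6-trichlorobenzoyl chloride, Et3N, toluene, rt; then 19, 75 °C
Reagents that add atoms: angelic acid, C/C=C(/C)C(=O)O
Why: The mixed anhydride should acylate the allylic C8 alcohol with retention at carbon and without Z to E isomerisation (Yamaguchi esterification).

Step 15
Reactants: 20 (1S,2R,3R,4S,6S)-3-acetoxy-1-methyl-4-[(3S)-6-methyl-3-{[(2Z)-2-methylbut-2-enoyl]oxy}hepta-1,5-dien-2-yl]-7-oxabicyclo[4.1.0]heptan-2-yl (2Z)-2-methylbut-2-enoate
Product: 21 (1S,2R,3R,4S,6S)-3-acetoxy-4-[(3S)-4-[(2S)-3,3-dimethyloxiran-2-yl]-3-{[(2Z)-2-methylbut-2-enoyl]oxy}but-1-en-2-yl]-1-methyl-7-oxabicyclo[4.1.0]heptan-2-yl (2Z)-2-methylbut-2-enoate (target)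
Conditions: L-fructose-derived Shi ketone (30 mol %), Oxone (2KHSO5·KHSO4·K2SO4), K2CO3, Bu4NHSO4, MeCN/dimethoxymethane–aq Na2B4O7 buffer, 0 °C
Reagents that add atoms: potassium peroxymonosulfate (from Oxone), [K+].[O-]S(=O)(=O)OO
Why: The chiral dioxirane should epoxidise only the electron-rich trisubstituted C10=C11 alkene through a spiro transition state, the L-fructose-derived ketone giving the S oxirane carbon (Shi epoxidation); the hindered 1,1-disubstituted alkene and the electron-poor angelate alkenes should not react.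

## Compound list

1 | 3-[(tert-butyldimethylsilyl)oxy]propanal | CC(C)(C)[Si](C)(C)OCCC=O | starting material
2 | (2E)-5-[(tert-butyldimethylsilyl)oxy]pent-2-enal | CC(C)(C)[Si](C)(C)OCC/C=C/C=O | intermediate
3 | methyl 3-oxopentanoate | CCC(=O)CC(=O)OC | starting material
4 | prop-2-en-1-yl 3-oxopentanoate | CCC(=O)CC(=O)OCC=C | intermediate
5 | prop-2-en-1-yl 2-acetoxy-3-oxopentanoate (racemic) | CCC(=O)C(OC(C)=O)C(=O)OCC=C | intermediate
6 | prop-2-en-1-yl (3R)-2-acetoxy-3-{2-[(TBS)oxy]ethyl}-5-oxo-2-propanoylpentanoate (both epimers at C2; not isolated) | CC(C)(C)[Si](C)(C)OCC[C@H](CC=O)C(OC(C)=O)(C(=O)OCC=C)C(=O)CC | intermediate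
7 | prop-2-en-1-yl (6R)-1-acetoxy-6-{2-[(TBS)oxy]ethyl}-4-hydroxy-3-methyl-2-oxocyclohexane-1-carboxylate (mixture at C1, C3, C4; not isolated) | CC(C)(C)[Si](C)(C)OCC[C@@H]1CC(O)C(C)C(=O)C1(OC(C)=O)C(=O)OCC=C | intermediate
8 | prop-2-en-1-yl (6S)-1-acetoxy-6-{2-[(TBS)oxy]ethyl}-3-methyl-2-oxocyclohex-3-ene-1-carboxylate (both epimers at C1) | CC(C)(C)[Si](C)(C)OCC[C@@H]1CC=C(C)C(=O)C1(OC(C)=O)C(=O)OCC=C | intermediate
9 | (1R,6S)-6-{2-[(TBS)oxy]ethyl}-3-methyl-2-oxocyclohex-3-en-1-yl acetate | CC(C)(C)[Si](C)(C)OCC[C@@H]1CC=C(C)C(=O)[C@@H]1OC(C)=O | intermediate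
10 | (1R,2S,6S)-6-{2-[(TBS)oxy]ethyl}-2-hydroxy-3-methylcyclohex-3-en-1-yl acetate | CC(C)(C)[Si](C)(C)OCC[C@@H]1CC=C(C)[C@H](O)[C@@H]1OC(C)=O | intermediate
11 | (1R,2R,3R,4R,6S)-4-{2-[(TBS)oxy]ethyl}-2-hydroxy-1-methyl-7-oxabicyclo[4.1.0]heptan-3-yl acetate | CC(C)(C)[Si](C)(C)OCC[C@@H]1C[C@@H]2O[C@]2(C)[C@H](O)[C@@H]1OC(C)=O | intermediate
12 | (1S,2R,3R,4R,6S)-3-acetoxy-4-{2-[(TBS)oxy]ethyl}-1-methyl-7-oxabicyclo[4.1.0]heptan-2-yl (2Z)-2-methylbut-2-enoate | CC(C)(C)[Si](C)(C)OCC[C@@H]1C[C@@H]2O[C@]2(C)[C@H](OC(=O)/C(C)=C\C)[C@@H]1OC(C)=O | intermediate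
13 | (1S,2R,3R,4R,6S)-3-acetoxy-4-(2-hydroxyethyl)-1-methyl-7-oxabicyclo[4.1.0]heptan-2-yl (2Z)-2-methylbut-2-enoate | OCC[C@@H]1C[C@@H]2O[C@]2(C)[C@H](OC(=O)/C(C)=C\C)[C@@H]1OC(C)=O | intermediate
14 | (1S,2R,3R,4S,6S)-3-acetoxy-1-methyl-4-(2-oxoethyl)-7-oxabicyclo[4.1.0]heptan-2-yl (2Z)-2-methylbut-2-enoate | O=CC[C@@H]1C[C@@H]2O[C@]2(C)[C@H](OC(=O)/C(C)=C\C)[C@@H]1OC(C)=O | intermediate
15 | (1S,2R,3R,4S,6S)-3-acetoxy-4-[1-(dimethylamino)-3-oxopropan-2-yl]-1-methyl-7-oxabicyclo[4.1.0]heptan-2-yl (2Z)-2-methylbut-2-enoate (both epimers at the side-chain carbon; not isolated) | CN(C)CC(C=O)[C@@H]1C[C@@H]2O[C@]2(C)[C@H](OC(=O)/C(C)=C\C)[C@@H]1OC(C)=O | intermediate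
16 | (1S,2R,3R,4S,6S)-3-acetoxy-1-methyl-4-(3-oxoprop-1-en-2-yl)-7-oxabicyclo[4.1.0]heptan-2-yl (2Z)-2-methylbut-2-enoate | C=C(C=O)[C@@H]1C[C@@H]2O[C@]2(C)[C@H](OC(=O)/C(C)=C\C)[C@@H]1OC(C)=O | intermediate
17 | diisopinocampheylborinate of alcohol 18 (not isolated) | C=C([C@H](CC=C)OB([C@@H]1C[C@@H]2C[C@@H](C2(C)C)[C@H]1C)[C@@H]1C[C@@H]2C[C@@H](C2(C)C)[C@H]1C)[C@@H]1C[C@@H]2O[C@]2(C)[C@H](OC(=O)/C(C)=C\C)[C@@H]1OC(C)=O | intermediate
18 | (1S,2R,3R,4S,6S)-3-acetoxy-4-[(3S)-3-hydroxyhexa-1,5-dien-2-yl]-1-methyl-7-oxabicyclo[4.1.0]heptan-2-yl (2Z)-2-methylbut-2-enoate | C=C([C@H](CC=C)O)[C@@H]1C[C@@H]2O[C@]2(C)[C@H](OC(=O)/C(C)=C\C)[C@@H]1OC(C)=O | intermediate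
19 | (1S,2R,3R,4S,6S)-3-acetoxy-4-[(3S)-3-hydroxy-6-methylhepta-1,5-dien-2-yl]-1-methyl-7-oxabicyclo[4.1.0]heptan-2-yl (2Z)-2-methylbut-2-enoate | C=C([C@H](CC=C(C)C)O)[C@@H]1C[C@@H]2O[C@]2(C)[C@H](OC(=O)/C(C)=C\C)[C@@H]1OC(C)=O | intermediate
20 | (1S,2R,3R,4S,6S)-3-acetoxy-1-methyl-4-[(3S)-6-methyl-3-{[(2Z)-2-methylbut-2-enoyl]oxy}hepta-1,5-dien-2-yl]-7-oxabicyclo[4.1.0]heptan-2-yl (2Z)-2-methylbut-2-enoate | C=C([C@H](CC=C(C)C)OC(=O)/C(C)=C\C)[C@@H]1C[C@@H]2O[C@]2(C)[C@H](OC(=O)/C(C)=C\C)[C@@H]1OC(C)=O | intermediate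
21 | (1S,2R,3R,4S,6S)-3-acetoxy-4-[(3S)-4-[(2S)-3,3-dimethyloxiran-2-yl]-3-{[(2Z)-2-methylbut-2-enoyl]oxy}but-1-en-2-yl]-1-methyl-7-oxabicyclo[4.1.0]heptan-2-yl (2Z)-2-methylbut-2-enoate | C=C([C@H](C[C@@H]1OC1(C)C)OC(=O)/C(C)=C\C)[C@@H]1C[C@@H]2O[C@]2(C)[C@H](OC(=O)/C(C)=C\C)[C@@H]1OC(C)=O | target

## Step count and risks

Total step count: 15. Longest linear sequence: 14 steps (steps 2 to 15, from 3).

Steps most likely to fail:

1. Step 4. The hindered tertiary acetoxy-bearing nucleophile may add too slowly. Acetyl transfer from 5 to the amine may deactivate the catalyst, or the quaternary adduct may undergo retro-Claisen cleavage. Dehydration may also stop at the aldol stage.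
Fallback: it sets out from compounds 2 and 4 and comes back at compound 8. The annulation is run with the unacetoxylated keto ester 4, the established donor class for this one-flask Michael/aldol condensation, under the same amine catalysis. This should give prop-2-en-1-yl (6S)-6-{2-[(TBS)oxy]ethyl}-3-methyl-2-oxocyclohex-3-ene-1-carboxylate F1. The acetoxy group is then introduced by Pb(OAc)4 acetoxylation of this cyclic β-keto ester (benzene, rt), which gives 8.

2. Step 5. The protonation of the enol may show poor facial selectivity, or the acetoxy-bearing carbon may equilibrate under the amine base after protonation; both would erode the cis relationship between acetate and side chain.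
Fallback: it sets out from compound 2 and comes back at compound 9, and it sets the acetoxy carbon by inversion instead of protonation. Enal 2 and commercial tert-butyl 3-oxopentanoate (CCC(=O)CC(=O)OC(C)(C)C) are combined under the same amine catalyst. TsOH (20 mol %) in toluene at 80 °C then converts the intermediate tert-butyl (6S)-6-{2-[(TBS)oxy]ethyl}-3-methyl-2-oxocyclohex-3-ene-1-carboxylate F2 into (5S)-5-{2-[(TBS)oxy]ethyl}-2-methylcyclohex-2-en-1-one F3 with loss of 2-methylpropene and CO2. Kinetic enolisation (LiN(SiMe3)2, THF, −78 °C) and oxidation with 2-(phenylsulfonyl)-3-phenyloxaziridine should place the hydroxyl anti to the neighbouring side chain and give (5S,6S)-5-{2-[(TBS)oxy]ethyl}-6-hydroxy-2-methylcyclohex-2-en-1-one F4. A Mitsunobu reaction with acetic acid (PPh3, diisopropyl azodicarboxylate, toluene, 0 °C) inverts that carbon and gives 9.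

3. Step 8. Under the hot, basic acylation conditions the acetyl group may migrate from the neighbouring cis oxygen to the free hydroxyl, which scrambles the two ester positions. The activated angelic acid may isomerise from Z to E, and the alcohol, flanked by a quaternary oxirane carbon, may acylate slowly.
Fallback: it sets out from compound 11 and comes back at compound 12, and it builds the Z alkene on the ester instead of transferring it. Alcohol 11 is acylated at rt with 2-[bis(2,2,2-trifluoroethoxy)phosphoryl]propanoic acid (N,N'-dicyclohexylcarbodiimide, DMAP cat., CH2Cl2). This should give (1S,2R,3R,4R,6S)-3-acetoxy-4-{2-[(TBS)oxy]ethyl}-1-methyl-7-oxabicyclo[4.1.0]heptan-2-yl 2-[bis(2,2,2-trifluoroethoxy)phosphoryl]propanoate F5. Deprotonation with KN(SiMe3)2/18-crown-6 in THF at −78 °C and addition of acetaldehyde should give the Z-configured 2-methylbut-2-enoate 12 (Still–Gennari olefination).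

Further compounds

F1 | step 4 | prop-2-en-1-yl (6S)-6-{2-[(tert-butyldimethylsilyl)oxy]ethyl}-3-methyl-2-oxocyclohex-3-ene-1-carboxylate | CC(C)(C)[Si](C)(C)OCC[C@@H]1CC=C(C)C(=O)C1C(=O)OCC=C
F2 | step 5 | tert-butyl (6S)-6-{2-[(tert-butyldimethylsilyl)oxy]ethyl}-3-methyl-2-oxocyclohex-3-ene-1-carboxylate | CC(C)(C)[Si](C)(C)OCC[C@@H]1CC=C(C)C(=O)C1C(=O)OC(C)(C)C
F3 | step 5 | (5S)-5-{2-[(tert-butyldimethylsilyl)oxy]ethyl}-2-methylcyclohex-2-en-1-one | CC(C)(C)[Si](C)(C)OCC[C@@H]1CC=C(C)C(=O)C1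
F4 | step 5 | (5S,6S)-5-{2-[(tert-butyldimethylsilyl)oxy]ethyl}-6-hydroxy-2-methylcyclohex-2-en-1-one | CC(C)(C)[Si](C)(C)OCC[C@@H]1CC=C(C)C(=O)[C@H]1O
F5 | step 8 | (1S,2R,3R,4R,6S)-3-acetoxy-4-{2-[(tert-butyldimethylsilyl)oxy]ethyl}-1-methyl-7-oxabicyclo[4.1.0]heptan-2-yl 2-[bis(2,2,2-trifluoroethoxy)phosphoryl]propanoate | CC(C)(C)[Si](C)(C)OCC[C@@H]1C[C@@H]2O[C@]2(C)[C@H](OC(=O)C(C)P(=O)(OCC(F)(F)F)OCC(F)(F)F)[C@@H]1OC(C)=O
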